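## Retrosynthetic overview
1. Quinone 27 comes from hydroquinone 26 (Ag2O). 26 comes from the tri-O-methyl macrocycle 24 (BBr3). Ring D travels as a 1,4-dimethoxyarene and is oxidised last.
2. 24 comes from the cyclic stilbene 23, made from dialdehyde 22. The 18-membered macrocycle is the only ring formed, closed at the A–D bridge by McMurry coupling.
3. 22 comes from diarylalkyne 21, made by Sonogashira union of AB alkyne 11 with CD triflate 20. These are two C16 halves, and the union builds the B–C bridge.
4. 11 is built by SNAr of guaiacol on 4-fluorobenzaldehyde, iodination para to OMe, then TMS-acetylene and desilylation.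
5. 20 is built by LDA/DMF formylation of 2-bromo-1,4-dimethoxybenzene, Ullmann etherification with resorcinol, then triflation.

Assumption: the target SMILES has no stereodescriptor, no stereocentre and no configurationally stable axis or plane. It is treated as achiral, so there is no enantiomer to control. The only stereo-element on the way is the alkene geometry of 23, which step 15 erases.

## Route

**Step 1**
Reactants: 1 1-bromo-4-fluorobenzene
Product: 4 4-fluorobenzaldehyde, via 4-fluorophenylmagnesium bromide 2 (not isolated), via bromomagnesium (dimethylamino)(4-fluorophenyl)methanolate 3 (not isolated)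
Conditions: Mg, THF, reflux; DMF, 0 °C → rt; 1 M HCl
Reagents that add atoms: N,N-dimethylformamide CN(C)C=O
Why: In this Bouveault aldehyde synthesis the aryl Grignard adds once to DMF, and the stable tetrahedral adduct collapses to the aldehyde only on acidic quench.

**Step 2**
Reactants: 5 catechol (1.5 equiv)
Product: 6 2-methoxyphenol (guaiacol)
Conditions: MeI (1.0 equiv), K2CO3 (1.0 equiv), acetone, reflux, N2
Reagents that add atoms: iodomethane CI
Why: Williamson mono-O-methylation with catechol in excess favours 6, which is freed from neutral veratrole by base extraction and from catechol by water washing.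

**Step 3**
Reactants: 4 4-fluorobenzaldehyde; 6 2-methoxyphenol
Product: 7 4-(2-methoxyphenoxy)benzaldehyde
Conditions: K2CO3, DMF, 120 °C
Reagents that add atoms: none
Why: In this SNAr reaction the para-formyl group stabilises the Meisenheimer adduct and fluoride is displaced by the phenoxide.

**Step 4**
Reactants: 7 4-(2-methoxyphenoxy)benzaldehyde
Product: 8 4-(5-iodo-2-methoxyphenoxy)benzaldehyde
Conditions: NIS (1.05 equiv), TFA (cat.), MeCN, rt, dark
Reagents that add atoms: N-iodosuccinimide O=C1CCC(=O)N1I
Why: Electrophilic aromatic iodination avoids the formyl-deactivated ring A, and OMe, a much stronger donor than the 4-formylphenoxy group, directs to its para position.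

**Step 5**
Reactants: 8 4-(5-iodo-2-methoxyphenoxy)benzaldehyde; 9 ethynyltrimethylsilane
Product: 10 4-{2-methoxy-5-[(trimethylsilyl)ethynyl]phenoxy}benzaldehyde
Conditions: PdCl2(PPh3)2 (2 mol %), CuI (4 mol %), Et3N, THF, rt
Reagents that add atoms: none
Why: Sonogashira coupling of an aryl iodide proceeds at room temperature and tolerates the aldehyde.

**Step 6**
Reactants: 10 4-{2-methoxy-5-[(trimethylsilyl)ethynyl]phenoxy}benzaldehyde
Product: 11 4-(5-ethynyl-2-methoxyphenoxy)benzaldehyde (AB fragment)
Conditions: K2CO3 (cat.), MeOH, rt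
Reagents that add atoms: none
Why: Methoxide-catalysed protiodesilylation cleaves the C(sp)–Si bond and leaves the non-enolisable aldehyde untouched.

**Step 7**
Reactants: 12 hydroquinone
Product: 13 1,4-dimethoxybenzene
Conditions: MeI (2.5 equiv), K2CO3, acetone, reflux, N2
Reagents that add atoms: iodomethane CI
Why: Exhaustive Williamson O-methylation masks the future quinone as a base- and organometal-stable dimethyl ether.

**Step 8**
Reactants: 13 1,4-dimethoxybenzene
Product: 14 2-bromo-1,4-dimethoxybenzene
Conditions: NBS (1.0 equiv), MeCN, rt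
Reagents that add atoms: N-bromosuccinimide O=C1CCC(=O)N1Br
Why: All four ring positions are equivalent in this electrophilic aromatic bromination, and the first bromine slows a second substitution.

**Step 9**
Reactants: 14 2-bromo-1,4-dimethoxybenzene
Product: 17 2-bromo-3,6-dimethoxybenzaldehyde, via (2-bromo-3,6-dimethoxyphenyl)lithium 15 (not isolated), via lithium (2-bromo-3,6-dimethoxyphenyl)(dimethylamino)methanolate 16 (not isolated)
Conditions: LDA (commercial, 1.1 equiv), THF, −78 °C, 1 h; DMF, −78 → 0 °C; 1 M HCl
Reagents that add atoms: N,N-dimethylformamide CN(C)C=O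
Why: In this directed ortho-metalation the amide base cannot undergo Br/Li exchange and removes the most acidic proton, flanked by Br and OMe, while holding −78 °C prevents aryne formation before the DMF quench.

**Step 10**
Reactants: 17 2-bromo-3,6-dimethoxybenzaldehyde; 18 resorcinol (4 equiv)
Product: 19 2-(3-hydroxyphenoxy)-3,6-dimethoxybenzaldehyde
Conditions: CuI (10 mol %), picolinic acid (20 mol %), K3PO4, DMSO, 90 °C, Ar
Reagents that add atoms: none
Why: In this ligand-accelerated Ullmann diaryl ether synthesis the ortho-formyl group activates the C–Br bond, and excess water-soluble resorcinol suppresses double arylation.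

**Step 11**
Reactants: 19 2-(3-hydroxyphenoxy)-3,6-dimethoxybenzaldehyde
Product: 20 3-(2-formyl-3,6-dimethoxyphenoxy)phenyl trifluoromethanesulfonate (CD fragment)
Conditions: Tf2O (1.1 equiv), pyridine, CH2Cl2, 0 °C
Reagents that add atoms: trifluoromethanesulfonic anhydride O=S(=O)(OS(=O)(=O)C(F)(F)F)C(F)(F)F
Why: O-Sulfonylation of the only free phenol turns it into a cross-coupling handle.

**Step 12 (fragment union)**
Reactants: 11 4-(5-ethynyl-2-methoxyphenoxy)benzaldehyde; 20 3-(2-formyl-3,6-dimethoxyphenoxy)phenyl trifluoromethanesulfonate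
Product: 21 2-[3-({3-(4-formylphenoxy)-4-methoxyphenyl}ethynyl)phenoxy]-3,6-dimethoxybenzaldehyde
Conditions: Pd(PPh3)4 (5 mol %), CuI (10 mol %), Et3N, DMF, 70 °C, degassed
Reagents that add atoms: none
Why: Sonogashira coupling of an aryl triflate with a terminal alkyne joins the two halves at the future B–C bridge and tolerates both aldehydes.

**Step 13**
Reactants: 21 diarylalkyne dialdehyde
Product: 22 2-[3-(2-{3-(4-formylphenoxy)-4-methoxyphenyl}ethyl)phenoxy]-3,6-dimethoxybenzaldehyde
Conditions: H2 (1 atm), 10 % Pd/C, Ph2S (cat.), EtOAc, rt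
Reagents that add atoms: none
Why: Sulfide-poisoned Pd/C in this chemoselective catalytic hydrogenation still saturates the alkyne fully but no longer reduces aromatic aldehydes, giving the flexible chain needed for ring closure.

**Step 14 (macrocyclisation)**
Reactants: 22 bibenzyl dialdehyde
Product: 23 macrocyclic stilbene, the 18-membered tri-O-methyl cyclophane with an A–CH=CH–D bridge (E/Z mixture, both isomers carried on)
Conditions: TiCl4 (12 equiv), Zn (24 equiv), pyridine, THF, reflux; 22 added by syringe pump over 12 h (about 1 mM)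
Reagents that add atoms: none
Why: In this intramolecular McMurry coupling low-valent titanium reductively couples and deoxygenates the two aryl aldehydes, pseudo-high dilution favours the ring over oligomers, and the alkene geometry is irrelevant.

**Step 15**
Reactants: 23 macrocyclic stilbene
Product: 24 tri-O-methyl dihydromarchantinquinone (saturated macrocycle with a 1,4-dimethoxy ring D and OMe on ring B)
Conditions: H2 (1 atm), 10 % Pd/C, EtOAc–EtOH, rt
Reagents that add atoms: none
Why: Catalytic hydrogenation converges both alkene isomers to the single ethano bridge, and the aryl ethers are inert.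

**Step 16**
Reactants: 24 tri-O-methyl dihydromarchantinquinone
Product: 26 dihydromarchantinquinone (macrocyclic hydroquinone-phenol, triol), via the tris(dibromoboryl) ether of the triol 25 (not isolated)
Conditions: BBr3 (6 equiv), CH2Cl2, −78 °C → rt; H2O, 0 °C, under Ar
Reagents that add atoms: none
Why: Lewis-acid ether cleavage with BBr3 takes off the three O–CH3 groups by bromide attack at methyl, while the diaryl ether C–O bonds cannot be cleaved this way.

**Step 17**
Reactants: 26 dihydromarchantinquinone
Product: 27 marchantinquinone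
Conditions: Ag2O (1.5 equiv), Na2SO4, Et2O–CH2Cl2, rt, 20 min, dark
Reagents that add atoms: none
Why: This neutral two-electron oxidation takes the hydroquinone, by far the most easily oxidised site, to the quinone within minutes, and it spares the para-blocked ring-B monophenol and the aryloxyquinone linkage.

## Compound list
1 | 1-bromo-4-fluorobenzene | Fc1ccc(Br)cc1 | starting material
2 | 4-fluorophenylmagnesium bromide | Fc1ccc([Mg]Br)cc1 | intermediate (not isolated)
3 | bromomagnesium (dimethylamino)(4-fluorophenyl)methanolate (racemic, transient) | CN(C)C(O[Mg]Br)c1ccc(F)cc1 | intermediate (not isolated)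
4 | 4-fluorobenzaldehyde | O=Cc1ccc(F)cc1 | intermediate
5 | catechol | Oc1ccccc1O | starting material
6 | 2-methoxyphenol | COc1ccccc1O | intermediate
7 | 4-(2-methoxyphenoxy)benzaldehyde | COc1ccccc1Oc1ccc(C=O)cc1 | intermediate
8 | 4-(5-iodo-2-methoxyphenoxy)benzaldehyde | COc1ccc(I)cc1Oc1ccc(C=O)cc1 | intermediate
9 | ethynyltrimethylsilane | C#C[Si](C)(C)C | starting material
10 | 4-{2-methoxy-5-[(trimethylsilyl)ethynyl]phenoxy}benzaldehyde | COc1ccc(C#C[Si](C)(C)C)cc1Oc1ccc(C=O)cc1 | intermediate
11 | 4-(5-ethynyl-2-methoxyphenoxy)benzaldehyde | COc1ccc(C#C)cc1Oc1ccc(C=O)cc1 | intermediate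
12 | hydroquinone | Oc1ccc(O)cc1 | starting material
13 | 1,4-dimethoxybenzene | COc1ccc(OC)cc1 | intermediate
14 | 2-bromo-1,4-dimethoxybenzene | COc1ccc(OC)c(Br)c1 | intermediate
15 | (2-bromo-3,6-dimethoxyphenyl)lithium | COc1ccc(OC)c([Li])c1Br | intermediate (not isolated)
16 | lithium (2-bromo-3,6-dimethoxyphenyl)(dimethylamino)methanolate (racemic, transient) | COc1ccc(OC)c(C(O[Li])N(C)C)c1Br | intermediate (not isolated)
17 | 2-bromo-3,6-dimethoxybenzaldehyde | COc1ccc(OC)c(C=O)c1Br | intermediate
18 | resorcinol | Oc1cccc(O)c1 | starting material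
19 | 2-(3-hydroxyphenoxy)-3,6-dimethoxybenzaldehyde | COc1ccc(OC)c(C=O)c1Oc1cccc(O)c1 | intermediate
20 | 3-(2-formyl-3,6-dimethoxyphenoxy)phenyl trifluoromethanesulfonate | COc1ccc(OC)c(C=O)c1Oc1cccc(OS(=O)(=O)C(F)(F)F)c1 | intermediate
21 | 2-[3-({3-(4-formylphenoxy)-4-methoxyphenyl}ethynyl)phenoxy]-3,6-dimethoxybenzaldehyde | COc1ccc(C#Cc2cccc(Oc3c(OC)ccc(OC)c3C=O)c2)cc1Oc1ccc(C=O)cc1 | intermediate
22 | 2-[3-(2-{3-(4-formylphenoxy)-4-methoxyphenyl}ethyl)phenoxy]-3,6-dimethoxybenzaldehyde | COc1ccc(CCc2cccc(Oc3c(OC)ccc(OC)c3C=O)c2)cc1Oc1ccc(C=O)cc1 | intermediate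
23 | macrocyclic stilbene, tri-O-methyl (E/Z mixture, geometry not specified) | COc1ccc(OC)c2c1C=Cc1ccc(cc1)Oc1cc(ccc1OC)CCc1cccc(c1)O2 | intermediate
24 | tri-O-methyl dihydromarchantinquinone | COc1ccc(OC)c2c1CCc1ccc(cc1)Oc1cc(ccc1OC)CCc1cccc(c1)O2 | intermediate
25 | tris(dibromoboryl) ether of dihydromarchantinquinone | BrB(Br)Oc1ccc(OB(Br)Br)c2c1CCc1ccc(cc1)Oc1cc(ccc1OB(Br)Br)CCc1cccc(c1)O2 | intermediate (not isolated)
26 | dihydromarchantinquinone (hydroquinone triol) | Oc1ccc(O)c2c1CCc1ccc(cc1)Oc1cc(ccc1O)CCc1cccc(c1)O2 | intermediate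
27 | marchantinquinone (achiral) | O=C1C=CC(=O)C2=C1CCc1ccc(cc1)Oc1cc(ccc1O)CCc1cccc(c1)O2 | target

## Counts
Total step count: 17.
Longest linear sequence: 11 steps (12 → 13 → 14 → 17 → 19 → 20 → 21 → 22 → 23 → 24 → 26 → 27). The arm from 1 or 5 through 7, 8, 10 and 11 is equally long.

## Three steps most likely to fail

**Step 10.** The bromide of 17 is flanked on both sides. Resorcinol can also arylate twice or condense as a carbon nucleophile with the aldehyde.

The fallback forms the ether before the formyl group exists and then places the aldehyde by directed metalation. It sets out from 14 and 18.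
- The same copper catalysis on the unhindered, aldehyde-free bromide gives 3-(2,5-dimethoxyphenoxy)phenol F1.
- TIPSCl and imidazole in DMF give [3-(2,5-dimethoxyphenoxy)phenoxy]triisopropylsilane F2. Its bulky, non-coordinating silyl ether keeps ring C from being metalated.
- n-BuLi/TMEDA in THF at 0 °C removes the proton between OMe and OAr on ring D. This gives {3,6-dimethoxy-2-[3-(triisopropylsilyloxy)phenoxy]phenyl}lithium F3.
- DMF gives lithium (dimethylamino){3,6-dimethoxy-2-[3-(triisopropylsilyloxy)phenoxy]phenyl}methanolate F4.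
- Acidic quench of F4 gives 3,6-dimethoxy-2-[3-(triisopropylsilyloxy)phenoxy]benzaldehyde F5.
- TBAF in THF removes the silyl group, and the route is rejoined at 19.

**Step 13.** The poisoned catalyst may stall at the stilbene stage, or a more active catalyst may attack the aldehydes.

The fallback takes the aldehydes out of play by a redox detour. It sets out from 21.
- NaBH4 in MeOH–THF gives the alkyne diol [2-{3-[(3-{4-(hydroxymethyl)phenoxy}-4-methoxyphenyl)ethynyl]phenoxy}-3,6-dimethoxyphenyl]methanol F6.
- Ordinary Pd/C with H2 in EtOAc, with a trace of Et3N against benzylic hydrogenolysis, gives the saturated diol [2-{3-[2-(3-{4-(hydroxymethyl)phenoxy}-4-methoxyphenyl)ethyl]phenoxy}-3,6-dimethoxyphenyl]methanol F7.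
- Activated MnO2 in CH2Cl2 oxidises both benzylic alcohols, and the route is rejoined at 22.

**Step 14.** This is the riskiest step, because oligomerisation, incomplete deoxygenation and ring strain all compete.

The fallback changes the ring closure from carbonyl coupling to olefin metathesis. It sets out from 22.
- Double Wittig methylenation (MePPh3Br, KOt-Bu, THF, 0 °C) gives the bis-styrene 2-[3-(2-{4-methoxy-3-(4-vinylphenoxy)phenyl}ethyl)phenoxy]-1,4-dimethoxy-3-vinylbenzene F8.
- Ring-closing metathesis (Hoveyda–Grubbs II, toluene, 80 °C, 1 mM, Ar sparge) initiates at the unhindered ring-A styrene and closes the same C=C bond. The route is rejoined at 23.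

## Further compounds
F1 | step 10 | 3-(2,5-dimethoxyphenoxy)phenol | COc1ccc(OC)c(Oc2cccc(O)c2)c1
F2 | step 10 | [3-(2,5-dimethoxyphenoxy)phenoxy]triisopropylsilane | COc1ccc(OC)c(Oc2cccc(O[Si](C(C)C)(C(C)C)C(C)C)c2)c1
F3 | step 10 | {3,6-dimethoxy-2-[3-(triisopropylsilyloxy)phenoxy]phenyl}lithium | COc1ccc(OC)c([Li])c1Oc1cccc(O[Si](C(C)C)(C(C)C)C(C)C)c1
F4 | step 10 | lithium (dimethylamino){3,6-dimethoxy-2-[3-(triisopropylsilyloxy)phenoxy]phenyl}methanolate | COc1ccc(OC)c(C(O[Li])N(C)C)c1Oc1cccc(O[Si](C(C)C)(C(C)C)C(C)C)c1
F5 | step 10 | 3,6-dimethoxy-2-[3-(triisopropylsilyloxy)phenoxy]benzaldehyde | COc1ccc(OC)c(C=O)c1Oc1cccc(O[Si](C(C)C)(C(C)C)C(C)C)c1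
F6 | step 13 | [2-{3-[(3-{4-(hydroxymethyl)phenoxy}-4-methoxyphenyl)ethynyl]phenoxy}-3,6-dimethoxyphenyl]methanol | COc1ccc(C#Cc2cccc(Oc3c(OC)ccc(OC)c3CO)c2)cc1Oc1ccc(CO)cc1
F7 | step 13 | [2-{3-[2-(3-{4-(hydroxymethyl)phenoxy}-4-methoxyphenyl)ethyl]phenoxy}-3,6-dimethoxyphenyl]methanol | COc1ccc(CCc2cccc(Oc3c(OC)ccc(OC)c3CO)c2)cc1Oc1ccc(CO)cc1
F8 | step 14 | 2-[3-(2-{4-methoxy-3-(4-vinylphenoxy)phenyl}ethyl)phenoxy]-1,4-dimethoxy-3-vinylbenzene | COc1ccc(CCc2cccc(Oc3c(OC)ccc(OC)c3C=C)c2)cc1Oc1ccc(C=C)cc1
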